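**Plan**

- Labdane numbering is used (ring A = C1–C5, C10; ring B = C5–C10; C20 on C10 is β). Retrosynthesis: the acid and the O3 ester are unmasked last, the 3α/6β carbinols go back to the 3,6-dione, and the C7H2–C8=C9–C11H2 unit goes back (1,6-reduction) to the 7,9(11)-dien-6-one. Ring B is then cut at C6–C7 and C8–C9 in one stroke.
- The feature that allows this cut: C6 and C9 of ring B stand 1,4 across the C5–C10 bond shared with ring A, so seco-ring B is a 4-alkynal (C6 formyl, C9≡C11 alkynyl, trans on ring A) and C7–C8–C17 is a propyne unit. A rhodium-catalysed 4-alkynal/alkyne [4+2] annulation rebuilds ring B with C6 as the ketone.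
- Further cuts: C11–C12 (alkynyl–allyl coupling with the C12–C16 bromide), then ring A at C1–C10 and C4–C5 (Diels–Alder reaction of a 2-silyloxydiene ester with an E-enal).
- Forward order: ring A, C9 alkyne, C4 methylation, C19 carbinol and its ester, side chain, ring B, redox adjustment, O3 ester, acid.
- Stereochemistry: C5/C10 from the catalyst-controlled Diels–Alder reaction of an E-enal; C4 from methylation anti to the C5 substituent; C3 and C6 from hydride attack on the rigid trans-decalin dione; C13=C14 (E) from a Wittig reaction.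

Key step: step 11

Assumption: the facial sense of the oxazaborolidinium catalyst in step 2 is taken from the usual model for 2-substituted enals; the antipodal catalyst is used without other change if the diene proves to add to the other face.

**Route**

Step 1
Reactants: 1 methyl 3-oxopent-4-enoate
Product: 2 methyl (2Z)-3-(triisopropylsilyloxy)penta-2,4-dienoate
Conditions: i-Pr3SiOTf (1.05 equiv), Et3N (1.3 equiv), Et2O, 0 °C
Reagents that add atoms: triisopropylsilyl trifluoromethanesulfonate, CC(C)[Si](C(C)C)(C(C)C)OS(=O)(=O)C(F)(F)F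
Why: O-silylation of the enolised β-keto ester (soft enolisation) should give the 2-silyloxy diene with the Z geometry of the chelated enol.

Step 2
Reactants: 2 methyl (2Z)-3-(triisopropylsilyloxy)penta-2,4-dienoate; 3 (2E)-4,4-dimethoxy-2-methylbut-2-enal
Product: 4 methyl 6-(dimethoxymethyl)-5-formyl-5-methyl-2-(triisopropylsilyloxy)cyclohex-2-ene-1-carboxylate (formyl trans to dimethoxymethyl; C5 and C10 of the target set; C4 unassigned)
Conditions: B-(o-tolyl)oxazaborolidine from (R)-α,α-diphenylprolinol (20 mol %), HNTf2 (18 mol %), CH2Cl2, −78 → −40 °C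
Reagents that add atoms: none
Why: Diels–Alder reaction under chiral Lewis-acid control: the oxazaborolidinium cation binds the formyl group of 3 and should leave the si face of the α-carbon open, which fixes C10 and C5 (trans because 3 is E), while the silyloxy group of 2 directs its ester-bearing terminus to the β-carbon (C4–C5) and its CH2 terminus to the α-carbon (C1–C10), an orientation that sterics also favour; C4 is left unassigned because it is planarised in step 4.

Step 3
Reactants: 4 methyl 6-(dimethoxymethyl)-5-formyl-5-methyl-2-(triisopropylsilyloxy)cyclohex-2-ene-1-carboxylate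
Product: 5 methyl 6-(dimethoxymethyl)-5-ethynyl-5-methyl-2-(triisopropylsilyloxy)cyclohex-2-ene-1-carboxylate
Conditions: dimethyl (1-diazo-2-oxopropyl)phosphonate (1.5 equiv), K2CO3 (2 equiv), MeOH, 0 °C → rt
Reagents that add atoms: dimethyl (1-diazo-2-oxopropyl)phosphonate, CC(=O)C(=[N+]=[N-])P(=O)(OC)OC
Why: Seyferth–Gilbert homologation in the Ohira–Bestmann form should turn the non-enolisable aldehyde into the terminal alkyne (C9≡C11) under carbonate conditions that the methyl ester and the bulky silyl enol ether tolerate, with no stereocenter of the target touched.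

Step 4
Reactants: 5 methyl 6-(dimethoxymethyl)-5-ethynyl-5-methyl-2-(triisopropylsilyloxy)cyclohex-2-ene-1-carboxylate
Product: 7 methyl 6-(dimethoxymethyl)-5-ethynyl-1,5-dimethyl-2-(triisopropylsilyloxy)cyclohex-2-ene-1-carboxylate (4α-methyl; 4β-ester), via dilithium acetylide enolate 6 (not isolated)
Conditions: LiN(i-Pr)2 (2.2 equiv), THF, −78 °C; MeI (1.1 equiv), −78 → −40 °C; then H2O
Reagents that add atoms: iodomethane, CI
Why: Alkylation of an ester enolate: the second equivalent of base only parks the alkyne as its acetylide (inert to MeI in THF at −78 °C), and MeI should enter the planar C4 enolate anti to the neighbouring C5 dimethoxymethyl group, which allylic strain pushes pseudo-axial, so that the methyl ends α and the ester (C19) β, cis to C6; a double-bond isomer of 5 would give the same dienolate.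

Step 5
Reactants: 7 methyl 6-(dimethoxymethyl)-5-ethynyl-1,5-dimethyl-2-(triisopropylsilyloxy)cyclohex-2-ene-1-carboxylate
Product: 9 3-(dimethoxymethyl)-4-ethynyl-2-(hydroxymethyl)-2,4-dimethylcyclohexan-1-one, via silyl enol ether alcohol 8 (not isolated)
Conditions: LiAlH4 (2 equiv), Et2O, 0 °C → rt, then H2O and aq. NaOH; crude 8 then Bu4NF (1.2 equiv), AcOH (1.5 equiv), THF, 0 °C
Reagents that add atoms: none
Why: Hydride reduction of the hindered ester gives the C19 carbinol while the C3 ketone stays masked as its silyl enol ether, and buffered fluoride then cleaves the enol ether to the β-hydroxy ketone (acetic acid suppresses retro-aldol loss of formaldehyde); C3 is kept as a ketone on purpose until ring A is locked in the decalin.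

Step 6
Reactants: 9 3-(dimethoxymethyl)-4-ethynyl-2-(hydroxymethyl)-2,4-dimethylcyclohexan-1-one
Product: 10 [2-(dimethoxymethyl)-3-ethynyl-1,3-dimethyl-6-oxocyclohexyl]methyl 3-methylbutanoate
Conditions: (i-BuCO)2O (1.5 equiv), DMAP (0.1 equiv), pyridine, CH2Cl2, 0 °C → rt
Reagents that add atoms: 3-methylbutanoic anhydride, CC(C)CC(=O)OC(=O)CC(C)C
Why: DMAP-catalysed acylation of the primary neopentyl alcohol installs the C19 isovalerate of the target now, because a free C19 hydroxyl would later close a lactol onto the C6 aldehyde.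

Step 7
Reactants: 11 1-hydroxypropan-2-one; 12 tert-butyl (triphenylphosphoranylidene)acetate
Product: 13 tert-butyl (2E)-4-hydroxy-3-methylbut-2-enoate
Conditions: CH2Cl2, rt → 40 °C
Reagents that add atoms: none
Why: Wittig reaction of a stabilised ylide with an α-hydroxy ketone should give mainly the E enoate (C13=C14 of the target); any Z isomer, which tends to lactonise, is removed by chromatography.

Step 8
Reactants: 13 tert-butyl (2E)-4-hydroxy-3-methylbut-2-enoate
Product: 14 tert-butyl (2E)-4-bromo-3-methylbut-2-enoate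
Conditions: CBr4 (1.2 equiv), PPh3 (1.25 equiv), CH2Cl2, 0 °C
Reagents that add atoms: tetrabromomethane, BrC(Br)(Br)Br
Why: Appel reaction: SN2 displacement on the activated primary allylic alcohol should leave the E alkene untouched.

Step 9
Reactants: 10 [2-(dimethoxymethyl)-3-ethynyl-1,3-dimethyl-6-oxocyclohexyl]methyl 3-methylbutanoate; 14 tert-butyl (2E)-4-bromo-3-methylbut-2-enoate
Product: 15 tert-butyl (2E)-6-[2-(dimethoxymethyl)-1,3-dimethyl-3-[(3-methylbutanoyloxy)methyl]-4-oxocyclohexyl]-3-methylhex-2-en-5-ynoate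
Conditions: CuI (10 mol %), Bu4NI (10 mol %), K2CO3 (1.5 equiv), DMF, rt
Reagents that add atoms: none
Why: Copper-catalysed coupling of a terminal alkyne with a primary allylic bromide (the copper acetylide substitutes at CH2Br) should form C11–C12 under carbonate conditions that the ketone, the esters and the acetal tolerate.

Step 10
Reactants: 15 tert-butyl (2E)-6-[2-(dimethoxymethyl)-1,3-dimethyl-3-[(3-methylbutanoyloxy)methyl]-4-oxocyclohexyl]-3-methylhex-2-en-5-ynoate
Product: 16 tert-butyl (2E)-6-[2-formyl-1,3-dimethyl-3-[(3-methylbutanoyloxy)methyl]-4-oxocyclohexyl]-3-methylhex-2-en-5-ynoate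
Conditions: pyridinium p-toluenesulfonate (0.3 equiv), acetone/H2O (10:1), 50 °C
Reagents that add atoms: water, O
Why: Mild acid-catalysed acetal hydrolysis should unmask the C6 aldehyde without cleaving the tert-butyl ester, and C5 keeps its configuration because the formyl group already sits trans to the alkynyl group.

Step 11
Reactants: 16 tert-butyl (2E)-6-[2-formyl-1,3-dimethyl-3-[(3-methylbutanoyloxy)methyl]-4-oxocyclohexyl]-3-methylhex-2-en-5-ynoate; 17 trimethyl(prop-1-yn-1-yl)silane
Product: 18 tert-butyl 19-(3-methylbutanoyloxy)-3,6-dioxo-7-(trimethylsilyl)labda-7,9(11),13E-trien-15-oate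
Conditions: [Rh(dppe)]2(BF4)2 (5 mol %; dppe = Ph2PCH2CH2PPh2), 17 (3 equiv), CH2Cl2, 25 → 40 °C
Reagents that add atoms: none
Why: Oxidative addition of the monovalent rhodium cation into the C6 aldehyde C–H bond gives an acylrhodium hydride held next to the C9≡C11 alkyne; syn-hydrorhodation (Rh to C9, H to C11) gives a five-membered acyl(alkenyl)rhodacycle, alkyne 17 inserts into the Rh–C9 bond and C–C reductive elimination then joins C7 to C6, so that C8–C9 and C6–C7 are made in one catalytic cycle. The closest known reaction type is the rhodium-catalysed [4+2] annulation of 4-alkynals with alkynes to 4-alkylidenecyclohex-2-enones. Ring B closes by reductive elimination from the seven-membered rhodacycle (a formal [4+2] of the four-carbon unit C6–C5–C10–C9 and the two alkyne carbons) and is trans-fused because C6 and C9 can both sit equatorial on ring A. No new stereocenter is formed: C5 and C10 are in place, the quaternary C10 blocks aromatisation, and the geometry of the C9=C11 alkene is of no consequence because C11 becomes CH2 in step 12. The step needs regioselective insertion (methyl-bearing carbon to C9, the other carbon to the acyl group), which the trimethylsilyl group of 17 should secure, since the bulky C9 migrates to the less hindered methyl-bearing carbon and rhodium prefers the silyl-bearing carbon. It also needs the annulation to outrun decarbonylation and closure to a cyclopentenone, which the chelating gauche arrangement of formyl and alkynyl groups and the excess of 17 should favour.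

Step 12
Reactants: 18 tert-butyl 19-(3-methylbutanoyloxy)-3,6-dioxo-7-(trimethylsilyl)labda-7,9(11),13E-trien-15-oate
Product: 20 tert-butyl 19-(3-methylbutanoyloxy)-3,6-dioxolabda-8,13E-dien-15-oate, via 7-silyl diketone 19 (not isolated)
Conditions: [(Ph3P)CuH]6 (0.5 equiv), H2O (3 equiv), degassed benzene/THF, rt; then Bu4NF (1.1 equiv), AcOH (2 equiv), THF, −20 °C
Reagents that add atoms: none
Why: Conjugate (1,6) hydride transfer from copper to C11, the unhindered δ-terminus of the linear dienone (the β-carbon C8 is fully substituted and flanked by the silyl group), should give the extended enolate, which is protonated at C7; buffered fluoride then cleaves the labile α-silyl ketone and the dienolate is again protonated kinetically at C7, so that the alkene ends at C8=C9 out of conjugation, while the hindered C3 ketone and the β,β-disubstituted enoate should not react.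

Step 13
Reactants: 20 tert-butyl 19-(3-methylbutanoyloxy)-3,6-dioxolabda-8,13E-dien-15-oate
Product: 21 tert-butyl 3α,6β-dihydroxy-19-(3-methylbutanoyloxy)labda-8,13E-dien-15-oate
Conditions: LiBH(s-Bu)3 (2.5 equiv), THF, −78 °C; then pH 7 buffer
Reagents that add atoms: none
Why: The bulky hydride should attack both ketones of the rigid trans-decalin along the equatorial trajectory: at C3 this gives the axial 3α-alcohol, and at C6 it comes from the α face because the β face is closed by the syn-axial C19 and C20 groups, which gives the axial 6β-alcohol; the esters survive at −78 °C and the anti (trans-diaxial) relation of O3 and C19 rules out acyl migration.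

Step 14
Reactants: 21 tert-butyl 3α,6β-dihydroxy-19-(3-methylbutanoyloxy)labda-8,13E-dien-15-oate
Product: 22 tert-butyl 6β-hydroxy-3α,19-bis(3-methylbutanoyloxy)labda-8,13E-dien-15-oate
Conditions: (i-BuCO)2O (1.3 equiv), DMAP (0.2 equiv), pyridine, CH2Cl2, 0 °C → rt
Reagents that add atoms: 3-methylbutanoic anhydride, CC(C)CC(=O)OC(=O)CC(C)C
Why: Site-selective DMAP-catalysed acylation: the axial 3α-hydroxyl has only syn-axial hydrogens and should react, whereas the 6β-hydroxyl, syn-axial to both C19 and C20, should be too shielded.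

Step 15
Reactants: 22 tert-butyl 6β-hydroxy-3α,19-bis(3-methylbutanoyloxy)labda-8,13E-dien-15-oate
Product: 23 6β-hydroxy-3α,19-bis(3-methylbutanoyloxy)labda-8,13E-dien-15-oic acid (CNP0333611.1)
Conditions: CF3CO2H/CH2Cl2 (1:5), 0 °C
Reagents that add atoms: none
Why: Acidolysis of the tert-butyl ester (loss of isobutene through the tert-butyl cation) should free the acid while the two isovalerates, which cannot ionise, stay in place.

**Compound list**

1 | methyl 3-oxopent-4-enoate | C=CC(=O)CC(=O)OC | starting material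
2 | methyl (2Z)-3-(triisopropylsilyloxy)penta-2,4-dienoate | C=C/C(O[Si](C(C)C)(C(C)C)C(C)C)=C/C(=O)OC | intermediate
3 | (2E)-4,4-dimethoxy-2-methylbut-2-enal | COC(OC)/C=C(\C)C=O | starting material
4 | methyl 6-(dimethoxymethyl)-5-formyl-5-methyl-2-(triisopropylsilyloxy)cyclohex-2-ene-1-carboxylate (formyl trans to dimethoxymethyl; C4 unassigned) | O=C[C@@]1(C)CC=C(O[Si](C(C)C)(C(C)C)C(C)C)C(C(=O)OC)[C@@H]1C(OC)OC | intermediate
5 | methyl 6-(dimethoxymethyl)-5-ethynyl-5-methyl-2-(triisopropylsilyloxy)cyclohex-2-ene-1-carboxylate | C#C[C@@]1(C)CC=C(O[Si](C(C)C)(C(C)C)C(C)C)C(C(=O)OC)[C@@H]1C(OC)OC | intermediate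
6 | dilithium acetylide ester enolate of 5 | [Li]C#C[C@@]1(C)CC=C(O[Si](C(C)C)(C(C)C)C(C)C)C(=C(OC)O[Li])[C@@H]1C(OC)OC | intermediate (not isolated)
7 | methyl 6-(dimethoxymethyl)-5-ethynyl-1,5-dimethyl-2-(triisopropylsilyloxy)cyclohex-2-ene-1-carboxylate (4α-methyl, 4β-ester, labdane numbering) | C#C[C@@]1(C)CC=C(O[Si](C(C)C)(C(C)C)C(C)C)[C@](C)(C(=O)OC)[C@@H]1C(OC)OC | intermediate
8 | [6-(dimethoxymethyl)-5-ethynyl-1,5-dimethyl-2-(triisopropylsilyloxy)cyclohex-2-en-1-yl]methanol | C#C[C@@]1(C)CC=C(O[Si](C(C)C)(C(C)C)C(C)C)[C@](C)(CO)[C@@H]1C(OC)OC | intermediate (not isolated)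
9 | 3-(dimethoxymethyl)-4-ethynyl-2-(hydroxymethyl)-2,4-dimethylcyclohexan-1-one | C#C[C@@]1(C)CCC(=O)[C@](C)(CO)[C@@H]1C(OC)OC | intermediate
10 | [2-(dimethoxymethyl)-3-ethynyl-1,3-dimethyl-6-oxocyclohexyl]methyl 3-methylbutanoate | C#C[C@@]1(C)CCC(=O)[C@](C)(COC(=O)CC(C)C)[C@@H]1C(OC)OC | intermediate
11 | 1-hydroxypropan-2-one | CC(=O)CO | starting material
12 | tert-butyl (triphenylphosphoranylidene)acetate | CC(C)(C)OC(=O)C=P(c1ccccc1)(c1ccccc1)c1ccccc1 | starting material
13 | tert-butyl (2E)-4-hydroxy-3-methylbut-2-enoate | CC(C)(C)OC(=O)/C=C(\C)CO | intermediate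
14 | tert-butyl (2E)-4-bromo-3-methylbut-2-enoate | CC(C)(C)OC(=O)/C=C(\C)CBr | intermediate
15 | tert-butyl (2E)-6-[2-(dimethoxymethyl)-1,3-dimethyl-3-[(3-methylbutanoyloxy)methyl]-4-oxocyclohexyl]-3-methylhex-2-en-5-ynoate | CC(C)(C)OC(=O)/C=C(\C)CC#C[C@@]1(C)CCC(=O)[C@](C)(COC(=O)CC(C)C)[C@@H]1C(OC)OC | intermediate
16 | tert-butyl (2E)-6-[2-formyl-1,3-dimethyl-3-[(3-methylbutanoyloxy)methyl]-4-oxocyclohexyl]-3-methylhex-2-en-5-ynoate | CC(C)(C)OC(=O)/C=C(\C)CC#C[C@@]1(C)CCC(=O)[C@](C)(COC(=O)CC(C)C)[C@@H]1C=O | intermediate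
17 | trimethyl(prop-1-yn-1-yl)silane | CC#C[Si](C)(C)C | starting material
18 | tert-butyl 19-(3-methylbutanoyloxy)-3,6-dioxo-7-(trimethylsilyl)labda-7,9(11),13E-trien-15-oate (C12 cis to C10 on the exocyclic alkene) | CC=1C(=C/C/C(C)=C/C(=O)OC(C)(C)C)/[C@@]2(C)CCC(=O)[C@](C)(COC(=O)CC(C)C)[C@@H]2C(=O)C=1[Si](C)(C)C | intermediate
19 | tert-butyl 19-(3-methylbutanoyloxy)-3,6-dioxo-7-(trimethylsilyl)labda-8,13E-dien-15-oate (C7 epimers) | CC1=C(CC/C(C)=C/C(=O)OC(C)(C)C)[C@@]2(C)CCC(=O)[C@](C)(COC(=O)CC(C)C)[C@@H]2C(=O)C1[Si](C)(C)C | intermediate (not isolated)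
20 | tert-butyl 19-(3-methylbutanoyloxy)-3,6-dioxolabda-8,13E-dien-15-oate | CC1=C(CC/C(C)=C/C(=O)OC(C)(C)C)[C@@]2(C)CCC(=O)[C@](C)(COC(=O)CC(C)C)[C@@H]2C(=O)C1 | intermediate
21 | tert-butyl 3α,6β-dihydroxy-19-(3-methylbutanoyloxy)labda-8,13E-dien-15-oate | CC1=C(CC/C(C)=C/C(=O)OC(C)(C)C)[C@@]2(C)CC[C@@H](O)[C@](C)(COC(=O)CC(C)C)[C@@H]2[C@H](O)C1 | intermediate
22 | tert-butyl 6β-hydroxy-3α,19-bis(3-methylbutanoyloxy)labda-8,13E-dien-15-oate | CC1=C(CC/C(C)=C/C(=O)OC(C)(C)C)[C@@]2(C)CC[C@@H](OC(=O)CC(C)C)[C@](C)(COC(=O)CC(C)C)[C@@H]2[C@H](O)C1 | intermediate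
23 | 6β-hydroxy-3α,19-bis(3-methylbutanoyloxy)labda-8,13E-dien-15-oic acid (CNP0333611.1) | CC1=C(CC/C(C)=C/C(=O)O)[C@@]2(C)CC[C@@H](OC(=O)CC(C)C)[C@](C)(COC(=O)CC(C)C)[C@@H]2[C@H](O)C1 | target

**Count and risks**

Total step count: 15. Longest linear sequence: 13 steps (steps 1–6 and 9–15); steps 7 and 8 make the side-chain bromide.

Steps most likely to fail:

1. Step 11. Insertion of the hindered silylalkyne into the rhodacycle may be slower than closure of the acylrhodium hydride onto its own alkyne (cyclopentenone formation) or than decarbonylation. The fallback sets out from 16, makes the two bonds one after the other, and comes back at 20. Barbier 2-bromoallylation of the aldehyde with 2,3-dibromopropene and In powder (THF/H2O) should give the bromoallyl carbinol F1 (C6–C7 bond). Reductive Heck cyclisation (Pd(OAc)2, PPh3, HCO2Na, DMF, 80 °C; 6-exo-dig carbopalladation of the C9≡C11 alkyne by the C8 alkenylpalladium, then formate reduction) should give the 8(17),9(11)-dien-6-ol F2 (C8–C9 bond). Dess–Martin oxidation followed by DBU should move the exocyclic C8=C17 bond into conjugation and give the silicon-free 7,9(11)-dien-6-one F3. The copper hydride 1,6-reduction of step 12, without the fluoride stage, then gives 20.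

2. Step 2. The boron Lewis acid may ionise the allylic dimethyl acetal, or the ester-bearing diene terminus may add too slowly to the trisubstituted enal, giving low conversion or poor facial selectivity. The fallback sets out from 3, uses a more reactive diene without a Lewis acid, and comes back at 7. 1-(Dimethylamino)-3-(tert-butyldimethylsilyloxy)buta-1,3-diene under hydrogen-bond catalysis by a tetra(1-naphthyl)-TADDOL (the enantiomer that exposes the same face) should give the aminocyclohexene cycloadduct F4. Work-up with HF in MeCN should give the 4-formyl enone F5, and the Ohira–Bestmann reaction the enone alkyne F6. Methoxycarbonylation at the only enolisable position (NaH, dimethyl carbonate) should give the β-keto ester F7, and K2CO3/MeI the 4α-methyl β-keto ester F8 (methyl anti to the C5 substituent). Conjugate reduction with LiBH(s-Bu)3 at −78 °C and trapping of the enolate with i-Pr3SiOTf then gives 7.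

3. Step 12. Hydride may be delivered to C8 (1,4) instead of C11 (1,6), or the dienolate may be protonated at C9 and slide the alkene into conjugation with the C6 ketone. The fallback sets out from 18 and comes back at 19. It replaces hydride transfer by electron transfer: SmI2 (2.2 equiv), MeOH, THF, −78 °C. The radical anion of the dienone should be protonated at the terminal C11, and after the second electron the samarium dienolate should be protonated kinetically at C7. This gives 19, which is desilylated as in step 12; no new compound arises.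

**Further compounds**

F1 | step 11 | tert-butyl (2E)-6-[2-(3-bromo-1-hydroxybut-3-en-1-yl)-1,3-dimethyl-3-[(3-methylbutanoyloxy)methyl]-4-oxocyclohexyl]-3-methylhex-2-en-5-ynoate (carbinol epimers) | CC(C)(C)OC(=O)/C=C(\C)CC#C[C@@]1(C)CCC(=O)[C@](C)(COC(=O)CC(C)C)[C@@H]1C(O)CC(Br)=C
F2 | step 11 | tert-butyl 6-hydroxy-19-(3-methylbutanoyloxy)-3-oxolabda-8(17),9(11),13E-trien-15-oate (C6 epimers) | C=C1C(=C/C/C(C)=C/C(=O)OC(C)(C)C)/[C@@]2(C)CCC(=O)[C@](C)(COC(=O)CC(C)C)[C@@H]2C(O)C1
F3 | step 11 | tert-butyl 19-(3-methylbutanoyloxy)-3,6-dioxolabda-7,9(11),13E-trien-15-oate | CC=1C(=C/C/C(C)=C/C(=O)OC(C)(C)C)/[C@@]2(C)CCC(=O)[C@](C)(COC(=O)CC(C)C)[C@@H]2C(=O)C=1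
F4 | step 2 | 6-(dimethoxymethyl)-2-(dimethylamino)-1-methyl-4-(tert-butyldimethylsilyloxy)cyclohex-3-ene-1-carbaldehyde (amine-bearing carbon unassigned) | O=C[C@@]1(C)C(N(C)C)C=C(O[Si](C)(C)C(C)(C)C)C[C@@H]1C(OC)OC
F5 | step 2 | 6-(dimethoxymethyl)-1-methyl-4-oxocyclohex-2-ene-1-carbaldehyde | O=C[C@@]1(C)C=CC(=O)C[C@@H]1C(OC)OC
F6 | step 2 | 5-(dimethoxymethyl)-4-ethynyl-4-methylcyclohex-2-en-1-one | C#C[C@@]1(C)C=CC(=O)C[C@@H]1C(OC)OC
F7 | step 2 | methyl 6-(dimethoxymethyl)-5-ethynyl-5-methyl-2-oxocyclohex-3-ene-1-carboxylate (C4 unassigned) | C#C[C@@]1(C)C=CC(=O)C(C(=O)OC)[C@@H]1C(OC)OC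
F8 | step 2 | methyl 6-(dimethoxymethyl)-5-ethynyl-1,5-dimethyl-2-oxocyclohex-3-ene-1-carboxylate | C#C[C@@]1(C)C=CC(=O)[C@](C)(C(=O)OC)[C@@H]1C(OC)OC
F0 | step 12 | none | none
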